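**Plan**
1. Enabling feature: C1 of the 2,8-dioxabicyclo[3.2.1]octane (bonded to O2 and O8) is a masked ketone. The tertiary carbinol carbon next to it is its α-carbon and the CH(OAc) carbon its β-carbon. The HO–C–CH2OAc unit is an acetate-opened epoxide of an α-methylene group. Ketal C, carbinol C and CH2OAc are therefore the three carbons of an alkoxyallene, and the bond to CH(OAc) is a Morita–Baylis–Hillman-type aldol bond.
2. Cuts, in order: aryl O–Si bonds and the secondary O-acetyl group; the CH2–OAc bond and the epoxide oxygen; in one event the CH(O)–C(=CH2) bond together with both ketal C–O bonds (C1–O8, C1–O2); the allene C–CH2 bond (methoxyallene + primary iodide); the acyl C–alkenyl bond (mevalonolactone + alkenyl iodide).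
3. Forward: a C9 alkenyllithium opens the C6 lactone, and methoxyallene is alkylated as a three-carbon linchpin. Union with the arylacetaldehyde then closes first the oxolane ring (C1–C7–C6–C5–O8) and then the 1,3-dioxane ring (C1–O2–C3–C4–C5–O8).
4. Stereochemistry: C5 comes from (R)-mevalonolactone (chiral pool) and C3 from CBS reduction; C1 is forced by the bridge. CH(OAc) is set by a chiral Lewis acid, the tertiary carbinol by hydroxyl-directed epoxidation (A1,2 strain, erythro), and the E-alkene by syn-carboalumination.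

Key step: step 13

Assumption: (R)-mevalonolactone and methoxyallene are purchased. "Si-face-selective antipode" means whichever enantiomer of the Cr(III) complex is found to attack the Si face of the arylacetaldehyde (both enantiomers of cis-1-amino-2-indanol are sold).

Step 1
Reactants: 1 5-bromo-2-methylpent-2-ene
Product: 2 6-methylhept-5-en-1-yne
Conditions: LiC≡CH·H2NCH2CH2NH2 (1.3 equiv), DMSO, 0 °C to rt
Reagents that add atoms: lithium acetylide–ethylenediamine complex, [Li]C#C.NCCN
Why: SN2 alkylation of lithium acetylide by an unhindered primary bromide in DMSO is a standard terminal-alkyne synthesis and creates no stereocentre.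

Step 2
Reactants: 2 6-methylhept-5-en-1-yne
Product: 4 (1E)-1-iodo-2,6-dimethylhepta-1,5-diene, via alkenyldimethylalane 3 (not isolated)
Conditions: Me3Al (2 equiv), Cp2ZrCl2 (0.25 equiv), CH2Cl2, 0 °C to rt; then I2, THF, −30 °C
Reagents that add atoms: trimethylaluminium, C[Al](C)C; iodine, II
Why: Negishi zirconium-catalysed carboalumination adds CH3 and Al syn across the terminal alkyne with Al at the terminus, and iodinolysis with retention fixes the E trisubstituted alkene of the target while the remote trisubstituted alkene is inert.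

Step 3
Reactants: 5 (R)-mevalonolactone
Product: 6 (4R)-4-methyl-4-(triethylsilyloxy)oxan-2-one
Conditions: TESOTf (1.2 equiv), 2,6-lutidine (1.5 equiv), CH2Cl2, 0 °C
Reagents that add atoms: triethylsilyl triflate, CC[Si](CC)(CC)OS(=O)(=O)C(F)(F)F
Why: Silyl triflate/lutidine O-silylation caps the hindered tertiary alcohol without enolising the lactone, and the chiral-pool stereocentre, the future C5 of the bicycle, is not touched.

Step 4
Reactants: 4 (1E)-1-iodo-2,6-dimethylhepta-1,5-diene; 6 (4R)-4-methyl-4-(triethylsilyloxy)oxan-2-one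
Product: 8 (3R,6E)-1-hydroxy-3,7,11-trimethyl-3-(triethylsilyloxy)dodeca-6,10-dien-5-one, via alkenyllithium 7 (not isolated)
Conditions: 4 (1.05 equiv), t-BuLi (2.1 equiv), Et2O, −78 °C; then 6, THF, −78 °C; AcOH in THF at −78 °C
Reagents that add atoms: none
Why: Iodine–lithium exchange keeps the alkene geometry, and mono-addition of an alkenyllithium to a δ-lactone stops at the tetrahedral alkoxide at −78 °C, which collapses to the conjugated hydroxy enone only on the cold acidic quench.

Step 5
Reactants: 8 (3R,6E)-1-hydroxy-3,7,11-trimethyl-3-(triethylsilyloxy)dodeca-6,10-dien-5-one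
Product: 9 (3S,6E)-1-iodo-3,7,11-trimethyl-3-(triethylsilyloxy)dodeca-6,10-dien-5-one
Conditions: I2 (1.2 equiv), PPh3 (1.2 equiv), imidazole (2.5 equiv), CH2Cl2, 0 °C
Reagents that add atoms: iodine, II
Why: Appel-type iodination converts the only free, primary hydroxyl into the iodide under buffered conditions that spare the tertiary silyl ether and the alkenes (the descriptor changes to 3S only because iodine alters the CIP ranking).

Step 6
Reactants: 9 (3S,6E)-1-iodo-3,7,11-trimethyl-3-(triethylsilyloxy)dodeca-6,10-dien-5-one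
Product: 10 (3S,5S,6E)-1-iodo-3,7,11-trimethyl-3-(triethylsilyloxy)dodeca-6,10-dien-5-ol
Conditions: (R)-Me-CBS (0.5 equiv), catecholborane (2 equiv), toluene, −78 °C; MeOH, pH 7 buffer work-up
Reagents that add atoms: none
Why: Corey–Bakshi–Shibata reduction treats the alkenyl arm as the large and the CH2 arm as the small substituent, so the (R)-catalyst should deliver hydride 1,2-selectively to give the 5S allylic alcohol (future C3 of the bicycle) by reagent control without touching the alkyl iodide.

Step 7
Reactants: 10 (3S,5S,6E)-1-iodo-3,7,11-trimethyl-3-(triethylsilyloxy)dodeca-6,10-dien-5-ol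
Product: 11 (3S,5S,6E)-1-iodo-3,7,11-trimethyl-3,5-bis(triethylsilyloxy)dodeca-6,10-diene
Conditions: TESCl (1.3 equiv), imidazole (2.5 equiv), DMAP (cat.), CH2Cl2, 0 °C to rt
Reagents that add atoms: chlorotriethylsilane, CC[Si](CC)(CC)Cl
Why: Imidazole-promoted silylation of the secondary allylic alcohol is faster than any ether-forming attack on the iodide and gives both future ketal oxygens the same transferable silyl group.

Step 8
Reactants: 11 (3S,5S,6E)-1-iodo-3,7,11-trimethyl-3,5-bis(triethylsilyloxy)dodeca-6,10-diene; 12 methoxyallene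
Product: 14 (6R,8S,9E)-3-methoxy-6,10,14-trimethyl-6,8-bis(triethylsilyloxy)pentadeca-1,2,9,13-tetraene, via 1-lithio-1-methoxyallene 13 (not isolated)
Conditions: 12 (3 equiv), n-BuLi (2.8 equiv), THF, −40 °C; then 11, DMPU, −78 °C to rt; Et3N-deactivated silica
Reagents that add atoms: none
Why: α-Lithiation of methoxyallene and SN2 alkylation at its oxygen-bearing carbon by a primary iodide is the standard route to 1-alkyl-1-alkoxyallenes and touches no stereocentre.

Step 9
Reactants: 15 2-methylbenzene-1,4-diol
Product: 16 1,4-bis(tert-butyldimethylsilyloxy)-2-methylbenzene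
Conditions: TBSCl (2.5 equiv), imidazole (5 equiv), DMF, rt
Reagents that add atoms: tert-butyldimethylsilyl chloride, CC(C)(C)[Si](C)(C)Cl
Why: Standard silylation protects both phenols as TBS ethers, which tolerate the mild acids, Lewis acids and oxidants used later and leave under buffered fluoride without harm to acetates.

Step 10
Reactants: 16 1,4-bis(tert-butyldimethylsilyloxy)-2-methylbenzene
Product: 17 1-bromo-2,5-bis(tert-butyldimethylsilyloxy)-4-methylbenzene
Conditions: NBS (1.05 equiv), MeCN, 0 °C, dark
Reagents that add atoms: N-bromosuccinimide, O=C1CCC(=O)N1Br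
Why: Electrophilic aromatic bromination goes to the position para to the methyl group and ortho to a silyloxy group, the most activated and least hindered site, as it does in the corresponding dimethyl ether.

Step 11
Reactants: 17 1-bromo-2,5-bis(tert-butyldimethylsilyloxy)-4-methylbenzene
Product: 18 1-allyl-2,5-bis(tert-butyldimethylsilyloxy)-4-methylbenzene
Conditions: allylSnBu3 (1.3 equiv), Pd(PPh3)4 (5 mol %), toluene, 100 °C
Reagents that add atoms: allyltributylstannane, C=CC[Sn](CCCC)(CCCC)CCCC
Why: Stille cross-coupling installs the allyl group under neutral conditions that spare the base-labile aryl silyl ethers.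

Step 12
Reactants: 18 1-allyl-2,5-bis(tert-butyldimethylsilyloxy)-4-methylbenzene
Product: 20 [2,5-bis(tert-butyldimethylsilyloxy)-4-methylphenyl]acetaldehyde, via vicinal diol 19 (not isolated)
Conditions: OsO4 (2 mol %), NaIO4 (4 equiv), 2,6-lutidine (2 equiv), aq. dioxane, rt
Reagents that add atoms: osmium tetroxide, O=[Os](=O)(=O)=O; sodium periodate, [Na+].[O-]I(=O)(=O)=O
Why: Lemieux–Johnson cleavage (catalytic dihydroxylation, then periodate glycol fission) shortens the allyl group to the arylacetaldehyde without the risk that ozone poses to the electron-rich ring.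

Step 13
Reactants: 14 (6R,8S,9E)-3-methoxy-6,10,14-trimethyl-6,8-bis(triethylsilyloxy)pentadeca-1,2,9,13-tetraene; 20 [2,5-bis(tert-butyldimethylsilyloxy)-4-methylphenyl]acetaldehyde
Product: 22 (2R)-1-[2,5-bis(tert-butyldimethylsilyloxy)-4-methylphenyl]-3-{(1R,3S,5R)-3-[(1E)-2,6-dimethylhepta-1,5-dien-1-yl]-5-methyl-2,8-dioxabicyclo[3.2.1]octan-1-yl}but-3-en-2-ol, via 2-methoxyoxolane 21 (not isolated)
Conditions: 20 (1.2 equiv), tridentate Schiff-base Cr(III) complex from cis-1-amino-2-indanol and 3-(1-adamantyl)-5-methylsalicylaldehyde (SbF6 salt, Si-face-selective antipode, 10 mol %), 2,6-di-tert-butyl-4-methylpyridine (10 mol %), 4 Å MS, CH2Cl2, −20 °C to rt; then PPTS (20 mol %), MeOH, 0 °C to rt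
Reagents that add atoms: none
Why: Proposed new method: the aldehyde bound to the chiral Cr(III) Lewis acid is attacked by the central allene carbon of 14, which is the β-carbon of the enol-ether π bond and thus the only strongly nucleophilic site, so that the bond between the future CH(OAc) carbon and the future tertiary carbinol carbon forms while the orthogonal C=CH2 bond survives and a methoxy-oxocarbenium ion appears at the future ketal carbon. This cation is captured by the tertiary OSiEt3 oxygen (5-exo-trig, oxolane ring C1–C7–C6–C5–O8) with passage of Et3Si to the chromium aldolate, which frees the catalyst and gives 21; PPTS/MeOH then strips the two remaining Et3Si groups, ionises the OMe group and lets the allylic oxygen add to the ring oxocarbenium ion (6-endo-trig counted through O8, 7-exo-trig counted through C6–C7), which closes the 1,3-dioxane ring. The closest known reaction types are the Lewis-acid-catalysed, also Cr(III)-catalysed enantioselective, α-acylvinyl (Mukaiyama-type) addition of 1-silyloxyallenes to aldehydes, the Cr(III)- and Ti(IV)-catalysed enantioselective carbonyl-ene addition of 2-methoxypropene to aldehydes, and the ketalisation of oxocarbenium ions by silyl ethers; new are the O-alkyl allene as donor in a one-to-one fragment union and the double internal capture. The carbinol centre (R) is set by the catalyst, which has to leave the Si face of 20 open, whereas C1 is not free: a [3.2.1] bridge can span only one face, so 5R forces 1R, and 3S places the dienyl chain equatorially on the dioxane chair. The step needs attack at the central and not the terminal allene carbon (secured by the OMe donor), reaction of the allene and not of the two trisubstituted alkenes (secured by its much higher HOMO), and capture at C1 and not at the =CH2 terminus (secured by the five- and six-membered closures and by the lack of a better external nucleophile), while the new oxygen cannot compete because it could only close an oxetane. Should proton loss from C7 (ene pathway) intervene instead of silyl transfer, the 2-methoxydiene so formed is reprotonated at C7 by PPTS and enters the same ketalisation manifold.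

Step 14
Reactants: 22 the allylic alcohol of step 13
Product: 23 (1R)-2-[2,5-bis(tert-butyldimethylsilyloxy)-4-methylphenyl]-1-[(2S)-2-{(1R,3S,5R)-3-[(1E)-2,6-dimethylhepta-1,5-dien-1-yl]-5-methyl-2,8-dioxabicyclo[3.2.1]octan-1-yl}oxiran-2-yl]ethan-1-ol
Conditions: VO(acac)2 (5 mol %), t-BuOOH (decane, 1.5 equiv), CH2Cl2, 0 °C to rt
Reagents that add atoms: tert-butyl hydroperoxide, CC(C)(C)OO
Why: Vanadium-catalysed hydroxyl-directed epoxidation reaches only the alkene of the one free allylic alcohol, and with the bulky ketal as geminal substituent A(1,2) strain makes the carbinol H eclipse it, so oxygen is delivered to the face that gives the erythro (1R,2S) epoxy alcohol.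

Step 15
Reactants: 23 the epoxy alcohol of step 14
Product: 24 (2S,3R)-4-[2,5-bis(tert-butyldimethylsilyloxy)-4-methylphenyl]-2,3-dihydroxy-2-{(1R,3S,5R)-3-[(1E)-2,6-dimethylhepta-1,5-dien-1-yl]-5-methyl-2,8-dioxabicyclo[3.2.1]octan-1-yl}butyl acetate
Conditions: Ti(OiPr)4 (1.5 equiv), AcOH (3 equiv), CH2Cl2, rt
Reagents that add atoms: acetic acid, CC(=O)O
Why: In the Ti(OiPr)4-mediated opening of a 2,3-epoxy alcohol by a carboxylic acid the chelated epoxide is attacked at its unhindered CH2 terminus, the tertiary C–O bond is not broken so 2S is kept, and the non-basic medium spares the aryl silyl ethers.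

Step 16
Reactants: 24 the monoacetate of step 15
Product: 25 (2S,3R)-4-[2,5-bis(tert-butyldimethylsilyloxy)-4-methylphenyl]-2-hydroxy-2-{(1R,3S,5R)-3-[(1E)-2,6-dimethylhepta-1,5-dien-1-yl]-5-methyl-2,8-dioxabicyclo[3.2.1]octan-1-yl}butane-1,3-diyl diacetate
Conditions: Ac2O (3 equiv), pyridine, DMAP (cat.), CH2Cl2, 0 °C to rt
Reagents that add atoms: acetic anhydride, CC(=O)OC(C)=O
Why: DMAP-catalysed acetylation esterifies the secondary alcohol with retention (and any primary hydroxyl exposed by acyl migration), while the hindered tertiary alcohol stays free.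

Step 17
Reactants: 25 the bis-silyl diacetate of step 16
Product: 26 CNP0160303.2
Conditions: TBAF/AcOH (1:1, 2.5 equiv), degassed THF, 0 °C, argon
Reagents that add atoms: none
Why: Fluoride desilylation cleaves aryl silyl ethers rapidly, and the acetic acid buffer protonates the phenoxides at once so that acetate cleavage, acyl migration and hydroquinone oxidation are avoided.

**Compound list**
1 | 5-bromo-2-methylpent-2-ene | CC(C)=CCCBr | starting material
2 | 6-methylhept-5-en-1-yne | C#CCCC=C(C)C | intermediate
3 | [(1E)-2,6-dimethylhepta-1,5-dien-1-yl]dimethylalane | C[Al](C)/C=C(\C)CCC=C(C)C | intermediate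
4 | (1E)-1-iodo-2,6-dimethylhepta-1,5-diene | I/C=C(\C)CCC=C(C)C | intermediate
5 | (R)-mevalonolactone, (4R)-4-hydroxy-4-methyloxan-2-one | C[C@@]1(O)CCOC(=O)C1 | starting material
6 | (4R)-4-methyl-4-(triethylsilyloxy)oxan-2-one | C[C@@]1(O[Si](CC)(CC)CC)CCOC(=O)C1 | intermediate
7 | [(1E)-2,6-dimethylhepta-1,5-dien-1-yl]lithium | [Li]/C=C(\C)CCC=C(C)C | intermediate
8 | (3R,6E)-1-hydroxy-3,7,11-trimethyl-3-(triethylsilyloxy)dodeca-6,10-dien-5-one | OCC[C@](C)(CC(=O)/C=C(\C)CCC=C(C)C)O[Si](CC)(CC)CC | intermediate
9 | (3S,6E)-1-iodo-3,7,11-trimethyl-3-(triethylsilyloxy)dodeca-6,10-dien-5-one | ICC[C@](C)(CC(=O)/C=C(\C)CCC=C(C)C)O[Si](CC)(CC)CC | intermediate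
10 | (3S,5S,6E)-1-iodo-3,7,11-trimethyl-3-(triethylsilyloxy)dodeca-6,10-dien-5-ol | ICC[C@](C)(C[C@@H](/C=C(\C)CCC=C(C)C)O)O[Si](CC)(CC)CC | intermediate
11 | (3S,5S,6E)-1-iodo-3,7,11-trimethyl-3,5-bis(triethylsilyloxy)dodeca-6,10-diene | ICC[C@](C)(C[C@@H](/C=C(\C)CCC=C(C)C)O[Si](CC)(CC)CC)O[Si](CC)(CC)CC | intermediate
12 | methoxyallene (1-methoxypropa-1,2-diene) | COC=C=C | starting material
13 | 1-lithio-1-methoxyallene | [Li]C(OC)=C=C | intermediate
14 | (6R,8S,9E)-3-methoxy-6,10,14-trimethyl-6,8-bis(triethylsilyloxy)pentadeca-1,2,9,13-tetraene | C=C=C(OC)CC[C@](C)(C[C@@H](/C=C(\C)CCC=C(C)C)O[Si](CC)(CC)CC)O[Si](CC)(CC)CC | intermediate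
15 | 2-methylbenzene-1,4-diol (methylhydroquinone) | Cc1cc(O)ccc1O | starting material
16 | 1,4-bis(tert-butyldimethylsilyloxy)-2-methylbenzene | Cc1cc(O[Si](C)(C)C(C)(C)C)ccc1O[Si](C)(C)C(C)(C)C | intermediate
17 | 1-bromo-2,5-bis(tert-butyldimethylsilyloxy)-4-methylbenzene | Cc1cc(O[Si](C)(C)C(C)(C)C)c(Br)cc1O[Si](C)(C)C(C)(C)C | intermediate
18 | 1-allyl-2,5-bis(tert-butyldimethylsilyloxy)-4-methylbenzene | C=CCc1cc(O[Si](C)(C)C(C)(C)C)c(C)cc1O[Si](C)(C)C(C)(C)C | intermediate
19 | 3-[2,5-bis(tert-butyldimethylsilyloxy)-4-methylphenyl]propane-1,2-diol (racemic) | OCC(O)Cc1cc(O[Si](C)(C)C(C)(C)C)c(C)cc1O[Si](C)(C)C(C)(C)C | intermediate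
20 | [2,5-bis(tert-butyldimethylsilyloxy)-4-methylphenyl]acetaldehyde | O=CCc1cc(O[Si](C)(C)C(C)(C)C)c(C)cc1O[Si](C)(C)C(C)(C)C | intermediate
21 | (5R)-2-methoxy-5-methyl-2-{(3R)-4-[2,5-bis(tert-butyldimethylsilyloxy)-4-methylphenyl]-3-(triethylsilyloxy)but-1-en-2-yl}-5-[(2S,3E)-4,8-dimethyl-2-(triethylsilyloxy)nona-3,7-dien-1-yl]oxolane (both anomers at C2) | C=C([C@@H](Cc1cc(O[Si](C)(C)C(C)(C)C)c(C)cc1O[Si](C)(C)C(C)(C)C)O[Si](CC)(CC)CC)C1(OC)CC[C@](C)(C[C@@H](/C=C(\C)CCC=C(C)C)O[Si](CC)(CC)CC)O1 | intermediate
22 | (2R)-1-[2,5-bis(tert-butyldimethylsilyloxy)-4-methylphenyl]-3-{(1R,3S,5R)-3-[(1E)-2,6-dimethylhepta-1,5-dien-1-yl]-5-methyl-2,8-dioxabicyclo[3.2.1]octan-1-yl}but-3-en-2-ol | C=C([C@@H](Cc1cc(O[Si](C)(C)C(C)(C)C)c(C)cc1O[Si](C)(C)C(C)(C)C)O)[C@]12CC[C@](C)(C[C@@H](/C=C(\C)CCC=C(C)C)O1)O2 | intermediate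
23 | (1R)-2-[2,5-bis(tert-butyldimethylsilyloxy)-4-methylphenyl]-1-[(2S)-2-{(1R,3S,5R)-3-[(1E)-2,6-dimethylhepta-1,5-dien-1-yl]-5-methyl-2,8-dioxabicyclo[3.2.1]octan-1-yl}oxiran-2-yl]ethan-1-ol | C1O[C@@]1([C@@H](Cc1cc(O[Si](C)(C)C(C)(C)C)c(C)cc1O[Si](C)(C)C(C)(C)C)O)[C@]12CC[C@](C)(C[C@@H](/C=C(\C)CCC=C(C)C)O1)O2 | intermediate
24 | (2S,3R)-4-[2,5-bis(tert-butyldimethylsilyloxy)-4-methylphenyl]-2,3-dihydroxy-2-{(1R,3S,5R)-3-[(1E)-2,6-dimethylhepta-1,5-dien-1-yl]-5-methyl-2,8-dioxabicyclo[3.2.1]octan-1-yl}butyl acetate | CC(=O)OC[C@](O)([C@@H](Cc1cc(O[Si](C)(C)C(C)(C)C)c(C)cc1O[Si](C)(C)C(C)(C)C)O)[C@]12CC[C@](C)(C[C@@H](/C=C(\C)CCC=C(C)C)O1)O2 | intermediate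
25 | (2S,3R)-4-[2,5-bis(tert-butyldimethylsilyloxy)-4-methylphenyl]-2-hydroxy-2-{(1R,3S,5R)-3-[(1E)-2,6-dimethylhepta-1,5-dien-1-yl]-5-methyl-2,8-dioxabicyclo[3.2.1]octan-1-yl}butane-1,3-diyl diacetate | CC(=O)OC[C@](O)([C@@H](Cc1cc(O[Si](C)(C)C(C)(C)C)c(C)cc1O[Si](C)(C)C(C)(C)C)OC(C)=O)[C@]12CC[C@](C)(C[C@@H](/C=C(\C)CCC=C(C)C)O1)O2 | intermediate
26 | CNP0160303.2, (2S,3R)-4-(2,5-dihydroxy-4-methylphenyl)-2-hydroxy-2-{(1R,3S,5R)-3-[(1E)-2,6-dimethylhepta-1,5-dien-1-yl]-5-methyl-2,8-dioxabicyclo[3.2.1]octan-1-yl}butane-1,3-diyl diacetate | CC(=O)OC[C@](O)([C@@H](Cc1cc(O)c(C)cc1O)OC(C)=O)[C@]12CC[C@](C)(C[C@@H](/C=C(\C)CCC=C(C)C)O1)O2 | target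

**Step count:** 17 steps in total. The longest linear sequence is 12 steps (steps 1, 2, 4–8, 13–17).

**Steps most likely to fail**

Step 13 (Proposed new method). The allenyl ether may be protonated or oligomerised faster than the C–C bond forms. Catalyst turnover by silyl transfer may be sluggish. Facial selectivity at the enolisable aldehyde may be poor. The fallback uses known chemistry, sets out from 14 and comes back at 22. TBAF in THF frees the allenyl ether diol F1. N-Iodosuccinimide (NaHCO3, CH2Cl2, −78 °C) then carries out the known haloalkoxylation of an alkoxyallene: iodine goes to the central carbon and the tertiary hydroxyl to the oxocarbenium carbon, giving the iodovinyl methyl ketal F2. PPTS closes this, with loss of methanol, to the 1-(1-iodoethenyl) bicyclic ketal F3. A Nozaki–Hiyama–Kishi coupling of F3 with 20 (CrCl2, cat. NiCl2, chiral oxazoline–sulfonamide ligand, Et3N, THF) then forms the same C–C bond and gives 22.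

Step 14. Oxygen transfer to a hindered 1,1-disubstituted alkene that the ketal deactivates inductively may be slow. Vanadium-mediated oxidation of the carbinol or undirected attack at the remote alkenes could then compete. The fallback sets out from 22 and comes back at 23. It replaces substrate-directed vanadium catalysis by reagent control in a stoichiometric Katsuki–Sharpless epoxidation, run as a matched kinetic resolution [Ti(OiPr)4, D-(−)-DIPT, t-BuOOH, 4 Å MS, CH2Cl2, −20 °C]. This system does not oxidise the carbinol. It delivers oxygen to the same face as required for the 2R alcohol and leaves any carbinol epimer carried over from step 13 unreacted. No new compound arises (F0).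

Step 6. Facial selectivity may be poor because the nominally small CH2 arm is β-quaternary and may rival the alkenyl arm in size. The fallback sets out from 9 and comes back at 10, and it gives up asymmetric induction in favour of separation and recycling. Luche reduction (NaBH4, CeCl3·7H2O, MeOH, −78 °C) gives both C5 epimers. These are diastereomers because of the fixed tertiary centre and are separated by chromatography. The 5S epimer is 10. The 5R epimer F4 is re-oxidised with MnO2 to 9 and reduced again.

**Further compounds**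
F1 | step 13 | (6R,8S,9E)-3-methoxy-6,10,14-trimethylpentadeca-1,2,9,13-tetraene-6,8-diol | C=C=C(OC)CC[C@](C)(C[C@@H](/C=C(\C)CCC=C(C)C)O)O
F2 | step 13 | (5R)-5-[(2S,3E)-2-hydroxy-4,8-dimethylnona-3,7-dien-1-yl]-2-(1-iodoethenyl)-2-methoxy-5-methyloxolane (both anomers) | C=C(I)C1(OC)CC[C@](C)(C[C@@H](/C=C(\C)CCC=C(C)C)O)O1
F3 | step 13 | (1R,3S,5R)-3-[(1E)-2,6-dimethylhepta-1,5-dien-1-yl]-1-(1-iodoethenyl)-5-methyl-2,8-dioxabicyclo[3.2.1]octane | C=C(I)[C@]12CC[C@](C)(C[C@@H](/C=C(\C)CCC=C(C)C)O1)O2
F0 | step 14 | none | none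
F4 | step 6 | (3S,5R,6E)-1-iodo-3,7,11-trimethyl-3-(triethylsilyloxy)dodeca-6,10-dien-5-ol | ICC[C@](C)(C[C@H](/C=C(\C)CCC=C(C)C)O)O[Si](CC)(CC)CC
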